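(The data are calculated for an exercise; scatter was added.)

In a one-step picture each starting material simply becomes target, yet spring still holds 25.0% intermediate at 4.00 h, and its target has stopped rising since about 2.00 h.

| flask | starting material | partner | protic impurity | free catalyst | second catalyst | remark | time |
|---|---|---|---|---|---|---|---|
| spring | 0.10 M | 0.15 M | 0.10 M | 10 mM | 4.5 mM | run made earlier |  |
| summer | 0.14 M | 0.15 M | 0.10 M | 10 mM | 4.5 mM | run made earlier |  |
| noon | 0.22 M | 0.15 M | 0.10 M | 10 mM | 4.5 mM | run made earlier |  |
| autumn | 0.10 M | 0.15 M | 0.10 M | 20 mM | 4.5 mM | run made earlier |  |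
| south | 0.10 M | 0.150 M | 0.100 M | 10 mM | 4.5 mM | a closed flask charged with all of it at once and left for 6.0 h | 6.0 h |
| east | 0.10 M (fed, over 3.00 h) | 0.150 M | 0.100 M | 10 mM | 4.5 mM | a stirred flask in which starting material is dosed at a steady rate over 3.00 h without added volume, worked up at 6.0 h | 6.0 h |
| north | 0.10 M | 0.150 M | 0.100 M | 10 mM | 4.5 mM | one stirred flow tank at steady state, fed with the mixture as stated, mean residence time 6.0 h |  |
| south-east | 0.10 M | 0.150 M | 0.100 M | 10 mM | 4.5 mM | a single well-mixed tank run continuously and read at steady state, 60.0 h in it on average |  |

- spring (time / h: intermediate / %, target / %, starting material / %): 0.667: 17.2, 43.1, 37.9; 1.33: 18.2, 60.0, 16.1; 2.00: 21.4, 65.4, 7.8; 3.00: 23.6, 64.3, 2.7; 4.00: 25.0, 63.5, 1.5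
- summer (time / h: intermediate / %, target / %, starting material / %): 0.250: 13.1, 16.5, 69.2; 0.500: 16.8, 33.5, 48.4; 1.00: 22.6, 50.2, 24.8; 2.00: 32.5, 54.2, 7.5; 4.00: 39.0, 52.4, 1.9
- noon (time / h: intermediate / %, target / %, starting material / %): 0.667: 23.6, 35.5, 39.2; 1.33: 40.3, 40.1, 16.1; 2.00: 48.6, 40.1, 8.9; 3.00: 53.4, 39.4, 3.0; 4.00: 55.4, 39.4, 1.8
- autumn (time / h: intermediate / %, target / %, starting material / %): 0.667: 22.9, 58.7, 14.5; 1.33: 19.5, 69.8, 3.5; 2.00: 17.8, 70.6, 0.7; 3.00: 17.9, 69.5, 0.1; 4.00: 17.1, 66.2, 0

(readings scatter by 0.5 percentage points)

- the stated concentrations are those of everything mixed, before any reaction; amounts are the same in each set-up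
- the feed brings no volume worth counting
- the earlier runs were made in a closed, stirred flask

* the set-up with the highest amount of intermediate at the outlet or at the end, in percent of the starting material put in ("none" if the first two lie within 2 percentage points) (south / east / north / south-east / none)
* amount of intermediate at the outlet or at the end, in percent of the starting material put in, south
* amount of intermediate at the outlet or at the end, in percent of the starting material put in, east
* amount of intermediate at the outlet or at the end, in percent of the starting material put in, north
* amount of intermediate at the outlet or at the end, in percent of the starting material put in, south-east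

Counted as fractions of the starting-material charge, partner stands at 150%, against a demand from starting material and impurity together of 200%, so partner is the limiting reagent and the shortfall is 50.0%. What stays stranded at the end, intermediate plus starting material, falls below that shortfall by the spared share, 23.5% in spring. In autumn, the same shortfall gives a spared share of 32.9%, while the conversion time of starting material, read from the first point, drops from 0.687 h in spring to 0.345 h.

My own reckoning takes the spared share as linear in the logarithm of the mean arrival time of intermediate. In east that time is half the dosing time plus the conversion time, 2.19 h, which is longer than in spring by a factor of 3.19. The spared share then shrinks to 7.69%, leaving 42.3% stranded in east, counted with its starting material.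

The forecast gave 26% for south, 39% for east, 10% for north and 8.5% for south-east, and chose east, since “slow dosing lets impurity eat partner first”.

The flask gives 25.4%, 43.3%, 12.1% and 11.8% in that order, with east highest.

    partner + target → over-reaction product (k = 6.40 × 10⁻⁴ /M/s)
    free catalyst + target → spent catalyst (k = 8.50 × 10⁻⁴ /M/s)
    partner + second catalyst + intermediate → second catalyst + target (k = 4.20 /M²/s)
    starting material + free catalyst → free catalyst + intermediate (k = 0.0410 /M/s)
    partner + protic impurity → quenched reagent (k = 0.00420 /M/s)

In east, starting material peaked at 24.9% of the charge while the dose ran, and the end holds 43.3% intermediate with 1.27% starting material, a spared share of 5.43% against the reckoned 7.69%. In south, charged at once, the intermediate alone leaves 24.6% beside spring's 23.5%, and 5.22% over-reaction product stands at the end. Left for 60.0 h, east holds 44.6% intermediate.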